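**Retrosynthetic overview**
- Target ⇒ 2,5-dibromo-3,6-dimethoxy-1,4-benzoquinone + 2 × N-[2-(3,3-dimethylpent-4-en-1-ynyl)phenyl]trifluoroacetamide: one palladium operation closes both pyrrole rings and forms both indole C3–quinone bonds, with the quinone already at its final oxidation level.
- Alkynyl anilide ⇒ 2-iodoaniline + an alkynylzinc generated in the flask from 3,3-dimethylpent-4-en-2-one (the volatile enyne is never isolated).
- Ketone ⇒ prenyl chloride + N-methoxy-N-methylacetamide (γ-selective Grignard acylation builds the quaternary reverse-prenyl carbon).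
- Ring order: the two benzo rings (2-iodoaniline) and the quinone ring (bromanil) are bought; the two pyrrole rings are closed last, both in the same step.

Assumption: the target SMILES contains no stereocentre and the compound is achiral, so "single enantiomer" is taken to mean the one constitution shown and no stereocontrol is needed.

**Step 1**
Reactants: 1 prenyl chloride (1-chloro-3-methylbut-2-ene); 2 N-methoxy-N-methylacetamide
Product: 4 3,3-dimethylpent-4-en-2-one, via prenylmagnesium chloride 3 (not isolated)
Conditions: Mg turnings, THF, 0 °C (slow addition of 1); then 2, −78 → 0 °C; aq NH4Cl; distil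
Reagents that add atoms: none
Why: Allylic Grignard reagents attack carbonyl electrophiles at the γ-carbon through a six-membered SE2' transition state, so this Weinreb ketone synthesis (stable chelate, no over-addition) gives the α,α-dimethyl-β,γ-unsaturated ketone; no stereocentre is formed.

**Step 2**
Reactants: 4 3,3-dimethylpent-4-en-2-one (1.3 equiv); 5 2-iodoaniline
Product: 9 2-(3,3-dimethylpent-4-en-1-yn-1-yl)aniline, via enol phosphate 6 (not isolated), via lithium acetylide 7 (not isolated), via alkynylzinc bromide 8 (not isolated)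
Conditions: LiN(iPr)2 (1.1 equiv), THF, −78 °C; ClP(O)(OEt)2, −78 °C → rt; LiN(iPr)2 (2.2 equiv), −78 °C → rt; ZnBr2, 0 °C; then 5, Pd(PPh3)4 (3 mol %), rt → 45 °C
Reagents that add atoms: none
Why: The ketone enolises only toward the methyl group, so enol phosphate formation and LiN(iPr)2-induced β-elimination (Negishi methyl ketone-to-alkyne conversion) give the lithium acetylide, which after Li-to-Zn exchange undergoes Negishi alkynylation with the aryl iodide in the presence of the free NH2.

**Step 3**
Reactants: 9 2-(3,3-dimethylpent-4-en-1-yn-1-yl)aniline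
Product: 10 N-[2-(3,3-dimethylpent-4-en-1-yn-1-yl)phenyl]-2,2,2-trifluoroacetamide
Conditions: (CF3CO)2O (1.2 equiv), pyridine, CH2Cl2, 0 °C
Reagents that add atoms: trifluoroacetic anhydride, O=C(OC(=O)C(F)(F)F)C(F)(F)F
Why: Simple N-acylation makes the N–H acidic enough for carbonate-mediated aminopalladation and masks the aniline nitrogen against conjugate addition to the quinone used in step 5.

**Step 4**
Reactants: 11 bromanil (2,3,5,6-tetrabromo-1,4-benzoquinone)
Product: 12 2,5-dibromo-3,6-dimethoxy-1,4-benzoquinone
Conditions: NaOMe (2.05 equiv), MeOH–THF, −10 °C → rt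
Reagents that add atoms: sodium methoxide, C[O-].[Na+]
Why: Addition–elimination (vinylogous acyl substitution) on the haloquinone: the first methoxy group deactivates its own vinylogous ester half, so the second methoxide enters at C5 and substitution stops at the 2,5-dimethoxy-3,6-dibromo pattern.

**Step 5**
Reactants: 10 N-[2-(3,3-dimethylpent-4-en-1-yn-1-yl)phenyl]-2,2,2-trifluoroacetamide (2.3 equiv, added slowly); 12 2,5-dibromo-3,6-dimethoxy-1,4-benzoquinone
Product: 15 2,5-dimethoxy-3,6-bis[2-(2-methylbut-3-en-2-yl)-1H-indol-3-yl]-1,4-benzoquinone, via monoindolyl bromoquinone 13 (not isolated), via bis(N-trifluoroacetyl) bisindolylquinone 14 (not isolated)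
Conditions: Pd(PPh3)4 (10 mol %), anhydrous Cs2CO3 (4 equiv), degassed MeCN, 60 °C; then MeOH, rt, 15 min; AcOH quench
Reagents that add atoms: none
Why: Proposed new method: zerovalent palladium inserts into the vinylogous acyl C–Br bond of 12 (as in Suzuki and Stille couplings of bromoquinones), the quinonyl–Pd–Br species π-activates the alkyne of the amidate of 10, anti-aminopalladation (5-endo-dig) closes the pyrrole ring with the tert-alkyl group at C2, and reductive elimination forms the indole C3–quinone bond; the sequence repeats at the second C–Br and methanol then removes the labile N-COCF3 groups; the closest known reaction is the Cacchi aminopalladation–reductive elimination of 2-alkynyltrifluoroacetanilides with aryl or vinyl halides; no stereocentre is formed.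

**Compound list**
1 | prenyl chloride (1-chloro-3-methylbut-2-ene) | CC(C)=CCCl | starting material
2 | N-methoxy-N-methylacetamide | CC(=O)N(C)OC | starting material
3 | prenylmagnesium chloride | CC(C)=CC[Mg]Cl | intermediate
4 | 3,3-dimethylpent-4-en-2-one | CC(=O)C(C)(C)C=C | intermediate
5 | 2-iodoaniline | Nc1ccccc1I | starting material
6 | diethyl 3,3-dimethylpenta-1,4-dien-2-yl phosphate | C=C(OP(=O)(OCC)OCC)C(C)(C)C=C | intermediate
7 | lithium 3,3-dimethylpent-4-en-1-yn-1-ide | [Li]C#CC(C)(C)C=C | intermediate
8 | (3,3-dimethylpent-4-en-1-yn-1-yl)zinc bromide | Br[Zn]C#CC(C)(C)C=C | intermediate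
9 | 2-(3,3-dimethylpent-4-en-1-yn-1-yl)aniline | Nc1ccccc1C#CC(C)(C)C=C | intermediate
10 | N-[2-(3,3-dimethylpent-4-en-1-yn-1-yl)phenyl]-2,2,2-trifluoroacetamide | O=C(Nc1ccccc1C#CC(C)(C)C=C)C(F)(F)F | intermediate
11 | bromanil (2,3,5,6-tetrabromo-1,4-benzoquinone) | O=C1C(Br)=C(Br)C(=O)C(Br)=C1Br | starting material
12 | 2,5-dibromo-3,6-dimethoxy-1,4-benzoquinone | COC1=C(Br)C(=O)C(OC)=C(Br)C1=O | intermediate
13 | 2-bromo-3,6-dimethoxy-5-[2-(2-methylbut-3-en-2-yl)-1-(trifluoroacetyl)indol-3-yl]-1,4-benzoquinone | COC1=C(Br)C(=O)C(OC)=C(c2c(C(C)(C)C=C)n(C(=O)C(F)(F)F)c3ccccc23)C1=O | intermediate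
14 | 2,5-dimethoxy-3,6-bis[2-(2-methylbut-3-en-2-yl)-1-(trifluoroacetyl)indol-3-yl]-1,4-benzoquinone | COC1=C(c2c(C(C)(C)C=C)n(C(=O)C(F)(F)F)c3ccccc23)C(=O)C(OC)=C(c2c(C(C)(C)C=C)n(C(=O)C(F)(F)F)c3ccccc23)C1=O | intermediate
15 | 2,5-dimethoxy-3,6-bis[2-(2-methylbut-3-en-2-yl)-1H-indol-3-yl]-1,4-benzoquinone (achiral) | C=CC(C)(C)c1[nH]c2ccccc2c1C1=C(OC)C(=O)C(c2c(C(C)(C)C=C)[nH]c3ccccc23)=C(OC)C1=O | target

**Step count**
Total steps: 5. Longest linear sequence: 4 (steps 1, 2, 3, 5; step 4 is a one-step side branch).

**Steps most likely to fail**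

Step 5 (double annulation on the bromoquinone). The amidate or free phosphine may attack the quinone, zerovalent palladium may be oxidised by it, and the reductive elimination is hindered. Protodepalladation to the 3-unsubstituted indole is less damaging, because that indole can still substitute the C–Br bond of 12 under the carbonate conditions and reach the same product. Fallback: run the same double ring closure at the hydroquinone oxidation level. It sets out from 12 and comes back at 15. Reductive acetylation of 12 (Zn, Ac2O, NaOAc) gives 2,5-dibromo-3,6-dimethoxy-1,4-phenylene diacetate F1, an ordinary aryl dibromide. Double aminopalladation–reductive elimination of F1 with 10 (Pd2(dba)3, XPhos, anhydrous Cs2CO3, MeCN, 80 °C) gives 2,5-dimethoxy-3,6-bis[2-(2-methylbut-3-en-2-yl)-1-(trifluoroacetyl)indol-3-yl]-1,4-phenylene diacetate F2. K2CO3 in MeOH under air removes all four acyl groups to give 2,5-dimethoxy-3,6-bis[2-(2-methylbut-3-en-2-yl)-1H-indol-3-yl]benzene-1,4-diol F3, which is oxidised in the same flask by air (or Ag2O) to 15.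

Step 2 (one-pot ketone-to-alkyne conversion, zincation and coupling). The elimination may be incomplete, and the coupling has to run in the presence of amine and phosphate salts. Fallback: build the alkyne from an aldehyde instead. It sets out from 3 and comes back at 7. Formylation of 3 with DMF (THF, 0 °C, acid work-up, γ-attack) gives 2,2-dimethylbut-3-enal F4. Ramirez olefination (CBr4, PPh3, CH2Cl2, 0 °C) gives the non-volatile 1,1-dibromo-3,3-dimethylpenta-1,4-diene F5. n-BuLi (2.1 equiv, THF, −78 °C) converts F5 by bromine–lithium exchange and Fritsch–Buttenberg–Wiechell rearrangement into lithium acetylide 7, from which ZnBr2 and the coupling with 5 proceed as in step 2.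

Step 4 (selective dimethanolysis of bromanil). Mixtures of mono-, di- and trimethoxy quinones or partial hydrolysis are possible. Fallback: hydrolyse first, then alkylate. It sets out from 11 and comes back at 12. Aqueous NaOH converts 11 into bromanilic acid F6 (2,5-dibromo-3,6-dihydroxy-1,4-benzoquinone), isolated after acidification; O-methylation with MeI and Ag2O in CHCl3 (or Me2SO4, K2CO3, acetone) gives 12.

**Further compounds**
F1 | step 5 | 2,5-dibromo-3,6-dimethoxy-1,4-phenylene diacetate | CC(=O)Oc1c(Br)c(OC)c(OC(C)=O)c(Br)c1OC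
F2 | step 5 | 2,5-dimethoxy-3,6-bis[2-(2-methylbut-3-en-2-yl)-1-(trifluoroacetyl)indol-3-yl]-1,4-phenylene diacetate | CC(=O)Oc1c(-c2c(C(C)(C)C=C)n(C(=O)C(F)(F)F)c3ccccc23)c(OC)c(OC(C)=O)c(-c2c(C(C)(C)C=C)n(C(=O)C(F)(F)F)c3ccccc23)c1OC
F3 | step 5 | 2,5-dimethoxy-3,6-bis[2-(2-methylbut-3-en-2-yl)-1H-indol-3-yl]benzene-1,4-diol | COc1c(O)c(-c2c(C(C)(C)C=C)[nH]c3ccccc23)c(OC)c(O)c1-c1c(C(C)(C)C=C)[nH]c2ccccc12
F4 | step 2 | 2,2-dimethylbut-3-enal | O=CC(C)(C)C=C
F5 | step 2 | 1,1-dibromo-3,3-dimethylpenta-1,4-diene | BrC(Br)=CC(C)(C)C=C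
F6 | step 4 | bromanilic acid (2,5-dibromo-3,6-dihydroxy-1,4-benzoquinone) | OC1=C(Br)C(=O)C(O)=C(Br)C1=O
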